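**Retrosynthetic overview**
1. Last operation: the 14-membered carbocycle and the cis α-methylene-γ-lactone are formed together by a chiral phosphoric acid-catalysed intramolecular allylboration of the C2 enal (C1–C2 bond) with in situ lactonisation.
2. The 2-alkoxycarbonyl allylboronate arm is attached by cross-metathesis to a C1 vinyl group; C13–C14 and the C13 stereocentre come from a chiral phosphoric acid-catalysed allylboration of a C13 enal.
3. The C11–C12 oxirane comes from a matched Sharpless epoxidation directed by the C13 carbinol; the C8 carbinol and the 6E-alkene come from Shi epoxidation of C7=C8, selenide opening and selenoxide elimination.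
4. C2–C13 with its three methyl groups is (2E,6E)-farnesyl acetate; SeO2 oxidises its terminal E-methyl group to the C13 aldehyde.
5. Ring order: oxirane on the open chain, then carbocycle and lactone in one operation.

Numbering: positions follow the cembrane skeleton of the target. C1 is the ring-fusion CH, C2 the lactone O–CH, then C3=C4(Me), C5, C6=C7, C8(Me)(OH), C9, C10, C11–C12(Me) oxirane, C13 (OAc), C14; C15, C16, C17 are the lactone α-carbon, carbonyl and exocyclic CH2.

Assumption: (2E,6E)-farnesyl acetate is bought as the single isomer, and the TRIP catalysts are taken to deliver allyl groups with the facial sense known for aryl and alkenyl aldehydes ((R)-catalyst to the Re face); if a sense proves reversed, the antipodal catalyst is used.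

**Step 1**
Reactants: 1 (2E,6E)-farnesyl acetate
Product: 3 (2E,6E,10E)-3,7,11-trimethyl-12-oxododeca-2,6,10-trien-1-yl acetate, via 12-hydroxy acetate 2 (not isolated)
Conditions: SeO2 (0.5 equiv), t-BuOOH (70% aq, 3 equiv), salicylic acid (10 mol %), CH2Cl2, 0 °C → rt; then MnO2 (15 equiv), rt
Reagents that add atoms: tert-butyl hydroperoxide, CC(C)(C)OO; selenium dioxide, O=[Se]=O
Why: Riley (SeO2) allylic oxidation proceeds by ene reaction and [2,3]-shift at the most electron-rich terminal trisubstituted alkene and selectively at its E-methyl group (C3=C4 is deactivated by the allylic acetate), and MnO2 then oxidises only the allylic alcohol; no stereocentre is formed.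

**Step 2**
Reactants: 3 (2E,6E,10E)-3,7,11-trimethyl-12-oxododeca-2,6,10-trien-1-yl acetate; 4 allylboronic acid pinacol ester
Product: 6 (2E,6E,10E,12S)-3,7,11-trimethylpentadeca-2,6,10,14-tetraene-1,12-diyl diacetate, via homoallylic alcohol 5 (not isolated)
Conditions: (S)-TRIP [(S)-3,3'-bis(2,4,6-triisopropylphenyl)-1,1'-binaphthyl-2,2'-diyl hydrogen phosphate] (5 mol %), 4 (1.2 equiv), PhMe, −30 °C; then MeOH (3 equiv), 0 °C; Ac2O (8 equiv), Et3N, DMAP (10 mol %), 0 °C → rt, one pot
Reagents that add atoms: acetic anhydride, CC(=O)OC(C)=O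
Why: Chiral phosphoric acid-catalysed allylboration of an aldehyde runs through a closed chair transition state in which the catalyst hydrogen-bonds a boronate oxygen and the formyl C–H, the (S)-catalyst sending the allyl group to the Si face of the α-methyl enal to set C13 as S (the first stereocentre), and the carbinol is acetylated in the same pot so that C11=C12 is electronically deactivated for step 3.

**Step 3**
Reactants: 6 (2E,6E,10E,12S)-3,7,11-trimethylpentadeca-2,6,10,14-tetraene-1,12-diyl diacetate
Product: 7 (2E,6R,7R,10E,12S)-6,7-epoxy-3,7,11-trimethylpentadeca-2,10,14-triene-1,12-diyl diacetate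
Conditions: D-fructose-derived Shi ketone (1,2:4,5-di-O-isopropylidene-β-D-erythro-2,3-hexodiulo-2,6-pyranose, 30 mol %), KHSO5 (as Oxone, 1.4 equiv), K2CO3, Bu4NHSO4 (4 mol %), MeCN–dimethoxymethane / aq Na2B4O7–Na2EDTA buffer (pH 10.5), 0 °C
Reagents that add atoms: potassium peroxymonosulfate, [K+].[O-]S(=O)(=O)OO
Why: In this Shi epoxidation (chiral dioxirane, spiro transition state) the only electron-rich alkene is C7=C8, since C3=C4 and C11=C12 are deactivated by allylic acetates and the vinyl group is slow, and the D-fructose-derived ketone gives the (R,R)-oxirane (cembrane 7R,8R), which fixes C8.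

**Step 4**
Reactants: 7 (2E,6R,7R,10E,12S)-6,7-epoxy-3,7,11-trimethylpentadeca-2,10,14-triene-1,12-diyl diacetate
Product: 10 (2E,5E,7R,10E,12S)-3,7,11-trimethylpentadeca-2,5,10,14-tetraene-1,7,12-triol, via epoxy diol 8 (not isolated), via hydroxy selenide 9 (not isolated)
Conditions: K2CO3 (0.2 equiv), MeOH, rt; then (PhSe)2 (0.8 equiv), NaBH4 (1.7 equiv), EtOH, 0 → 70 °C; then THF, pyridine, 30% H2O2, 0 °C → rt
Reagents that add atoms: none
Why: After acetate methanolysis, phenylselenolate opens the trisubstituted oxirane by SN2 attack at the less hindered C7 and the selenoxide syn-eliminates towards C6 only, because C8 carries no hydrogen (Sharpless-type epoxide to allylic alcohol transposition), giving the 6E-alkene and the tertiary carbinol with its C8–O bond untouched (8R retained).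

**Step 5**
Reactants: 10 (2E,5E,7R,10E,12S)-3,7,11-trimethylpentadeca-2,5,10,14-tetraene-1,7,12-triol
Product: 11 (2E,5E,7R,10E,12S)-7,12-dihydroxy-3,7,11-trimethylpentadeca-2,5,10,14-tetraenal
Conditions: TEMPO (10 mol %), PhI(OAc)2 (1.1 equiv), CH2Cl2, 0 °C → rt
Reagents that add atoms: none
Why: Oxoammonium (TEMPO/PhI(OAc)2) oxidation is sterically selective for the primary allylic alcohol over the secondary and tertiary ones and gives the 2E-enal without touching a stereocentre.

**Step 6**
Reactants: 11 (2E,5E,7R,10E,12S)-7,12-dihydroxy-3,7,11-trimethylpentadeca-2,5,10,14-tetraenal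
Product: 13 (2E,5E,7R,10S,11R,12S)-12-acetoxy-10,11-epoxy-7-hydroxy-3,7,11-trimethylpentadeca-2,5,14-trienal, via epoxy alcohol 12 (not isolated)
Conditions: Ti(OiPr)4 (0.2 equiv), L-(+)-diisopropyl tartrate (0.3 equiv), t-BuOOH (in decane, 1.5 equiv), 4 Å MS, CH2Cl2, −20 °C; then P(OMe)3, −20 °C; then Ac2O (3 equiv), pyridine, DMAP (10 mol %), −20 → 0 °C
Reagents that add atoms: tert-butyl hydroperoxide, CC(C)(C)OO; acetic anhydride, CC(=O)OC(C)=O
Why: This is a Sharpless asymmetric epoxidation in its matched kinetic-resolution mode, in which L-(+)-tartrate makes the (13S) secondary allylic alcohol the fast-reacting enantiomer and gives the erythro oxirane (cembrane 11S,12R) while the tertiary allylic C8 alcohol, the enal and the homoallylic vinyl group are inert, and in situ acetylation installs the C13 acetate (the descriptor at the methyl-bearing oxirane carbon changes from S in 12 to R in 13 only through ligand priority).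

**Step 7**
Reactants: 14 methyl 2-(bromomethyl)acrylate; 15 bis(pinacolato)diboron
Product: 16 methyl 2-[(4,4,5,5-tetramethyl-1,3,2-dioxaborolan-2-yl)methyl]acrylate
Conditions: CuCl (10 mol %), LiCl (10 mol %), KOAc (1.1 equiv), DMF, rt
Reagents that add atoms: none
Why: Copper-catalysed borylation of an allylic halide with B2pin2 (borylcopper conjugate addition then bromide elimination, SN2') is a standard entry to 2-alkoxycarbonyl allylboronates; no stereocentre is formed.

**Step 8**
Reactants: 13 (2E,5E,7R,10S,11R,12S)-12-acetoxy-10,11-epoxy-7-hydroxy-3,7,11-trimethylpentadeca-2,5,14-trienal; 16 methyl 2-[(4,4,5,5-tetramethyl-1,3,2-dioxaborolan-2-yl)methyl]acrylate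
Product: 17 methyl (2E,5S,6R,7S,10R,11E,14E)-5-acetoxy-6,7-epoxy-10-hydroxy-6,10,14-trimethyl-16-oxo-2-[(4,4,5,5-tetramethyl-1,3,2-dioxaborolan-2-yl)methyl]hexadeca-2,11,14-trienoate
Conditions: 16 (4 equiv), second-generation Hoveyda–Grubbs catalyst (10 mol %), CH2Cl2 (0.05 M), 40 °C
Reagents that add atoms: none
Why: Olefin cross-metathesis of a terminal alkene with a 1,1-disubstituted acrylate (as with methacrylates) engages only the monosubstituted vinyl group and gives the thermodynamically favoured trisubstituted enoate with C14 trans to the ester and so cis to CH2Bpin, the geometry needed for a cis-lactone, while the ester-deactivated boronate does not add to the enal at this temperature.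

**Step 9**
Reactants: 17 methyl (2E,5S,6R,7S,10R,11E,14E)-5-acetoxy-6,7-epoxy-10-hydroxy-6,10,14-trimethyl-16-oxo-2-[(4,4,5,5-tetramethyl-1,3,2-dioxaborolan-2-yl)methyl]hexadeca-2,11,14-trienoate
Product: 19 (1S,2S,3E,6E,8R,11S,12R,13S)-13-acetoxy-11,12-epoxy-8-hydroxycembra-3,6,15(17)-trien-16,2-olide (CNP0288879.3), via borate ester 18 (not isolated)
Conditions: (R)-TRIP (20 mol %), 4 Å MS, PhMe (0.002 M, slow addition of 17), 25 °C, 72 h; then PPTS (20 mol %), 25 °C
Reagents that add atoms: none
Why: Proposed new method: chiral phosphoric acid-catalysed intramolecular allylboration of a 2-alkoxycarbonyl allylboronate onto an enal, closing the 14-membered ring; the P–OH hydrogen-bonds a pinacol oxygen and the P=O the formyl C–H, which accelerates the closed chair transition state while the uncatalysed addition of these ester-deactivated boronates is negligible at 2 mM, so the (R)-catalyst selects the Re face of the C2 aldehyde (C2 = S), the boronate geometry (C14 cis to CH2B, hence axial) enforces the syn adduct (C1 = S), and the resulting borate lactonises to the cis-fused α-methylene lactone; the closest known reactions are the phosphoric acid-catalysed intermolecular allylboration of aldehydes with allyl pinacolboronates and the Brønsted or Lewis acid-catalysed 2-alkoxycarbonyl allylboration–lactonisation of aldehydes.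

**Compound list**
1 | (2E,6E)-farnesyl acetate [(2E,6E)-3,7,11-trimethyldodeca-2,6,10-trien-1-yl acetate] | CC(=O)OC/C=C(\C)CC/C=C(\C)CCC=C(C)C | starting material
2 | (2E,6E,10E)-12-hydroxy-3,7,11-trimethyldodeca-2,6,10-trien-1-yl acetate | CC(=O)OC/C=C(\C)CC/C=C(\C)CC/C=C(\C)CO | intermediate
3 | (2E,6E,10E)-3,7,11-trimethyl-12-oxododeca-2,6,10-trien-1-yl acetate | CC(=O)OC/C=C(\C)CC/C=C(\C)CC/C=C(\C)C=O | intermediate
4 | allylboronic acid pinacol ester (2-allyl-4,4,5,5-tetramethyl-1,3,2-dioxaborolane) | C=CCB1OC(C)(C)C(C)(C)O1 | starting material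
5 | (2E,6E,10E,12S)-12-hydroxy-3,7,11-trimethylpentadeca-2,6,10,14-tetraen-1-yl acetate | CC(=O)OC/C=C(\C)CC/C=C(\C)CC/C=C(\C)[C@@H](O)CC=C | intermediate
6 | (2E,6E,10E,12S)-3,7,11-trimethylpentadeca-2,6,10,14-tetraene-1,12-diyl diacetate | CC(=O)OC/C=C(\C)CC/C=C(\C)CC/C=C(\C)[C@@H](OC(C)=O)CC=C | intermediate
7 | (2E,6R,7R,10E,12S)-6,7-epoxy-3,7,11-trimethylpentadeca-2,10,14-triene-1,12-diyl diacetate | CC(=O)OC/C=C(\C)CC[C@H]1O[C@]1(C)CC/C=C(\C)[C@@H](OC(C)=O)CC=C | intermediate
8 | (2E,6R,7R,10E,12S)-6,7-epoxy-3,7,11-trimethylpentadeca-2,10,14-triene-1,12-diol | OC/C=C(\C)CC[C@H]1O[C@]1(C)CC/C=C(\C)[C@@H](O)CC=C | intermediate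
9 | (2E,6S,7R,10E,12S)-3,7,11-trimethyl-6-(phenylselanyl)pentadeca-2,10,14-triene-1,7,12-triol | OC/C=C(\C)CC[C@H]([Se]c1ccccc1)[C@](C)(O)CC/C=C(\C)[C@@H](O)CC=C | intermediate
10 | (2E,5E,7R,10E,12S)-3,7,11-trimethylpentadeca-2,5,10,14-tetraene-1,7,12-triol | OC/C=C(\C)C/C=C/[C@](C)(O)CC/C=C(\C)[C@@H](O)CC=C | intermediate
11 | (2E,5E,7R,10E,12S)-7,12-dihydroxy-3,7,11-trimethylpentadeca-2,5,10,14-tetraenal | O=C/C=C(\C)C/C=C/[C@](C)(O)CC/C=C(\C)[C@@H](O)CC=C | intermediate
12 | (2E,5E,7R,10S,11S,12S)-10,11-epoxy-7,12-dihydroxy-3,7,11-trimethylpentadeca-2,5,14-trienal | O=C/C=C(\C)C/C=C/[C@](C)(O)CC[C@@H]1O[C@@]1(C)[C@@H](O)CC=C | intermediate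
13 | (2E,5E,7R,10S,11R,12S)-12-acetoxy-10,11-epoxy-7-hydroxy-3,7,11-trimethylpentadeca-2,5,14-trienal | O=C/C=C(\C)C/C=C/[C@](C)(O)CC[C@@H]1O[C@@]1(C)[C@@H](OC(C)=O)CC=C | intermediate
14 | methyl 2-(bromomethyl)acrylate | C=C(CBr)C(=O)OC | starting material
15 | bis(pinacolato)diboron | CC1(C)OB(OC1(C)C)B1OC(C)(C)C(C)(C)O1 | starting material
16 | methyl 2-[(4,4,5,5-tetramethyl-1,3,2-dioxaborolan-2-yl)methyl]acrylate | C=C(CB1OC(C)(C)C(C)(C)O1)C(=O)OC | intermediate
17 | methyl (2E,5S,6R,7S,10R,11E,14E)-5-acetoxy-6,7-epoxy-10-hydroxy-6,10,14-trimethyl-16-oxo-2-[(4,4,5,5-tetramethyl-1,3,2-dioxaborolan-2-yl)methyl]hexadeca-2,11,14-trienoate (C14 cis to CH2Bpin) | O=C/C=C(\C)C/C=C/[C@](C)(O)CC[C@@H]1O[C@@]1(C)[C@@H](OC(C)=O)C/C=C(\CB1OC(C)(C)C(C)(C)O1)C(=O)OC | intermediate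
18 | methyl 2-[(1S,2S,3E,6E,8R,11S,12R,13S)-13-acetoxy-11,12-epoxy-8-hydroxy-4,8,12-trimethyl-2-(pinacolboryloxy)cyclotetradeca-3,6-dien-1-yl]acrylate (cembrane numbering) | COC(=O)C(=C)[C@H]1[C@@H](OB2OC(C)(C)C(C)(C)O2)/C=C(\C)C/C=C/[C@](C)(O)CC[C@@H]3O[C@@]3(C)[C@@H](OC(C)=O)C1 | intermediate
19 | (1S,2S,3E,6E,8R,11S,12R,13S)-13-acetoxy-11,12-epoxy-8-hydroxycembra-3,6,15(17)-trien-16,2-olide (CNP0288879.3) | C=C1C(=O)O[C@H]2/C=C(\C)C/C=C/[C@](C)(O)CC[C@@H]3O[C@@]3(C)[C@@H](OC(C)=O)C[C@@H]12 | target

**Step count**
Total: 9 steps. Longest linear sequence: 8 steps (steps 1–6, 8 and 9); step 7 makes the metathesis partner.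

**Steps most likely to fail, with fallbacks**

Step 9 (the new macrocyclising allylboration). The phosphoric acid may not turn over the ester-deactivated boronate, may give poor facial control against the resident stereocentres, or may let the C8 hydroxyl open the oxirane. The fallback closes the ring with known chromium chemistry and sets out from 13. Cross-metathesis of 13 with commercial 14 (second-generation Hoveyda–Grubbs catalyst, CH2Cl2, 40 °C) gives the (Z)-allylic bromide F1. Slow addition of F1 to CrCl2 (6 equiv) in THF at 2 mM is a Nozaki–Hiyama-type Barbier allylation through an allylchromium species of trivalent chromium and a chair transition state, as used for cembranolide lactones. It gives the cis γ-hydroxy ester F2, which lactonises (spontaneously or with PPTS) and so comes back to the route at 19. Face selection is then substrate-controlled and diastereomers are separated at the end.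

Step 8 (cross-metathesis with the boron-bearing acrylate). The Lewis-acidic allylboronate may slow the ruthenium catalyst or protodeboronate, and the E/Z ratio at C1=C15 may be modest. The fallback brings boron in after the metathesis and sets out from 13 and 14. Compound 14 with KOAc in DMF gives methyl 2-(acetoxymethyl)acrylate F3. Cross-metathesis of 13 with F3 gives the allylic acetate F4. Base-free Pd2(dba)3-catalysed borylation of F4 with 15 (PhMe, 50 °C; π-allylpalladium formation and B–B transmetalation, the enal being a spectator) gives 17, where the route is rejoined.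

Step 6 (epoxidation beside a free tertiary allylic alcohol and an enal). The titanium Lewis acid could promote attack of the C8 hydroxyl on the new oxirane (tetrahydrofuran formation), or the reaction could be sluggish. The fallback switches from reagent control to substrate control and sets out from 11. VO(acac)2 (2 mol %) and t-BuOOH in CH2Cl2 at 0 °C epoxidise the secondary allylic alcohol under allylic 1,2-strain control from the C12 methyl group, which favours the same erythro epoxy alcohol 12. Acetylation (Ac2O, pyridine, DMAP) then returns to 13; no new compound is made (F0).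

Further compounds
F1 | step 9 | methyl (2Z,5S,6R,7S,10R,11E,14E)-5-acetoxy-2-(bromomethyl)-6,7-epoxy-10-hydroxy-6,10,14-trimethyl-16-oxohexadeca-2,11,14-trienoate | O=C/C=C(\C)C/C=C/[C@](C)(O)CC[C@@H]1O[C@@]1(C)[C@@H](OC(C)=O)C/C=C(\CBr)C(=O)OC
F2 | step 9 | methyl 2-[(1S,2S,3E,6E,8R,11S,12R,13S)-13-acetoxy-11,12-epoxy-2,8-dihydroxy-4,8,12-trimethylcyclotetradeca-3,6-dien-1-yl]acrylate (cembrane numbering) | COC(=O)C(=C)[C@H]1[C@@H](O)/C=C(\C)C/C=C/[C@](C)(O)CC[C@@H]3O[C@@]3(C)[C@@H](OC(C)=O)C1
F3 | step 8 | methyl 2-(acetoxymethyl)acrylate | C=C(COC(C)=O)C(=O)OC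
F4 | step 8 | methyl (2E,5S,6R,7S,10R,11E,14E)-5-acetoxy-2-(acetoxymethyl)-6,7-epoxy-10-hydroxy-6,10,14-trimethyl-16-oxohexadeca-2,11,14-trienoate | O=C/C=C(\C)C/C=C/[C@](C)(O)CC[C@@H]1O[C@@]1(C)[C@@H](OC(C)=O)C/C=C(\COC(C)=O)C(=O)OC
F0 | step 6 | none | none
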